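**Retrosynthetic overview**

- The target comes from acylation of the secondary C6 hydroxyl of a hydroazulene diol that already carries the C10 acetate.
- Both rings come from one Lewis-acid cationic cascade of an acyclic (Z)-dienyl tertiary acetate bearing an aldehyde silyl enol ether. SN1 C-alkylation closes the five-membered ring, the oxocarbenium ion released closes the seven-membered ring by a diene–Prins step, and the acetate returns at C10.
- The cascade substrate comes from Z-selective semi-hydrogenation of an enyne, made by adding the acetylide of 2-methylbut-1-en-3-yne to a methyl ketone and acetylating the alkoxide.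
- The ketone with its enol ether comes from ozonolysis of (S)-terpinen-4-ol (ten carbons and the carbinol stereocentre) followed by chemoselective silylation.
- Ring order: cyclopentane first, cycloheptene second, in the same flask; the chiral-pool carbinol centre controls C1, C5, C6 and C10.

Assumption: (S)-terpinen-4-ol is bought as the single enantiomer (≥98% ee; material of lower ee would be enriched first), and carbon labels C1–C10 in the explanations follow daucane numbering of the target (C1 methyl-bearing ring-fusion carbon, C4 isopropyl carbinol, C5 ring-fusion CH, C6 anisoyloxy carbon, C8=C9 alkene, C10 acetoxy carbon).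

**Route**

Step 1
Reactants: 1 (S)-terpinen-4-ol
Product: 3 (3S)-3-hydroxy-6-oxo-3-(propan-2-yl)heptanal, via ozonide 2 (not isolated)
Conditions: O3, CH2Cl2, −78 °C; then PPh3, −78 °C to rt; used crude
Reagents that add atoms: ozone, [O-][O+]=O
Why: Ozonolysis (Criegee cleavage) with reductive work-up turns the only C=C bond into a methyl ketone (future C1) and an aldehyde (future C6) and leaves the tertiary carbinol stereocentre (future C4) untouched, so no new stereocentre is formed.

Step 2
Reactants: 3 (3S)-3-hydroxy-6-oxo-3-(propan-2-yl)heptanal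
Product: 4 (5R,6Z)-5-(propan-2-yl)-5,7-bis[(triethylsilyl)oxy]hept-6-en-2-one
Conditions: Et3SiOTf (2.2 equiv), Et3N (3 equiv), CH2Cl2, −78 °C
Reagents that add atoms: triethylsilyl trifluoromethanesulfonate, CC[Si](CC)(CC)OS(=O)(=O)C(F)(F)F
Why: Soft enolisation and O-silylation with a silyl triflate and amine at −78 °C should convert the unhindered, more acidic aldehyde α-CH2 into the silyl enol ether and the tertiary hydroxyl into its silyl ether faster than the methyl ketone is enolised, which gives the later C5 nucleophile and masks the C4 oxygen; no stereocentre is formed and the enol ether geometry is of no consequence.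

Step 3
Reactants: 4 (5R,6Z)-5-(propan-2-yl)-5,7-bis[(triethylsilyl)oxy]hept-6-en-2-one, 5 2-methylbut-1-en-3-yne
Product: 8 (5RS,8R,9Z)-2,5-dimethyl-8-(propan-2-yl)-8,10-bis[(triethylsilyl)oxy]deca-1,9-dien-3-yn-5-yl acetate, via lithium acetylide 6 (not isolated), via lithium alkoxide 7 (not isolated)
Conditions: 5, n-BuLi, THF, −78 °C; add 4, −78 °C; then Ac2O, −78 to 0 °C
Reagents that add atoms: acetic anhydride, CC(=O)OC(C)=O
Why: 1,2-Addition of a lithium acetylide to the methyl ketone (alkynylation) followed by O-acetylation of the tertiary lithium alkoxide installs C7–C10, the C8 methyl and the leaving group; the new carbinol carbon forms as both epimers, which does not matter because it becomes a planar cation in step 5.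

Step 4
Reactants: 8 (5RS,8R,9Z)-2,5-dimethyl-8-(propan-2-yl)-8,10-bis[(triethylsilyl)oxy]deca-1,9-dien-3-yn-5-yl acetate
Product: 9 (3Z,5RS,8R,9Z)-2,5-dimethyl-8-(propan-2-yl)-8,10-bis[(triethylsilyl)oxy]deca-1,3,9-trien-5-yl acetate
Conditions: H2 (1 atm), Pd on CaCO3 poisoned with Pb(OAc)2, quinoline, hexane/EtOAc, rt, stopped after 1 equiv H2; used at once
Reagents that add atoms: none
Why: Lindlar-type semi-hydrogenation adds H2 syn to the alkyne only and gives the (Z)-1,3-diene that the seven-membered ring closure needs, while the enol ether, the 1,1-disubstituted alkene and the tertiary acetate are not reduced; no stereocentre is formed.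

Step 5
Reactants: 9 (3Z,5RS,8R,9Z)-2,5-dimethyl-8-(propan-2-yl)-8,10-bis[(triethylsilyl)oxy]deca-1,3,9-trien-5-yl acetate
Product: 11 (3R,3aS,4S,8R,8aS)-3,4-dihydroxy-6,8a-dimethyl-3-(propan-2-yl)-1,2,3,3a,4,5,8,8a-octahydroazulen-8-yl acetate, via bicyclic bis-silyl ether 10 (not isolated)
Conditions: Me3SiOTf (10 mol%), 2,6-di-tert-butyl-4-methylpyridine (20 mol%), CH2Cl2 (5 mM), −78 to −40 °C; then HF·pyridine, THF, 0 °C to rt
Reagents that add atoms: none
Why: Proposed new method: Me3SiOTf ionises the tertiary doubly allylic acetate to a pentadienyl cation that the tethered silyl enol ether captures 5-exo at C1 (SN1 α-tert-alkylation of an enol silane, closest known type the Reetz alkylation); the O-silyl oxocarbenium ion so released at C6 is attacked by the terminal CH2 of the (Z)-diene (diene–Prins closure of the seven-membered ring, closest known type the Mukaiyama aldol–Prins cascade), and the resulting allyl cation takes acetate back from Me3SiOAc at C10, giving the trisubstituted C8=C9 alkene and regenerating the catalyst; C1 and C5 are set in the first closure through an envelope transition state that keeps isopropyl, the enol carbon and the dienyl group pseudo-equatorial and pairs only the small methyl and silyloxy groups 1,3-diaxially, C6 by attack on the oxocarbenium conformer with oxygen anti to C4, and C10 by acetate approach anti to the angular methyl, after which HF·pyridine removes both silyl groups.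

Step 6
Reactants: 11 (3R,3aS,4S,8R,8aS)-3,4-dihydroxy-6,8a-dimethyl-3-(propan-2-yl)-1,2,3,3a,4,5,8,8a-octahydroazulen-8-yl acetate
Product: 12 (3R,3aS,4S,8R,8aS)-8-(acetyloxy)-3-hydroxy-6,8a-dimethyl-3-(propan-2-yl)-1,2,3,3a,4,5,8,8a-octahydroazulen-4-yl 4-methoxybenzoate
Conditions: 4-MeOC6H4COCl, pyridine, 4-(dimethylamino)pyridine (cat.), CH2Cl2, 0 °C to rt
Reagents that add atoms: 4-methoxybenzoyl chloride, COc1ccc(cc1)C(Cl)=O
Why: Nucleophile-catalysed O-acylation (esterification) takes place only at the secondary C6 hydroxyl because the C4 hydroxyl is tertiary and flanked by isopropyl, so the target forms without touching any stereocentre or the allylic acetate.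

**Compound list**

1 | (S)-terpinen-4-ol, (1S)-4-methyl-1-(propan-2-yl)cyclohex-3-en-1-ol | CC(C)[C@]1(O)CCC(C)=CC1 | starting material
2 | secondary ozonide of 1, (4S)-1-methyl-4-(propan-2-yl)-7,8,9-trioxabicyclo[4.2.1]nonan-4-ol (bridgehead epimers) | CC(C)[C@]1(O)CCC2(C)OOC(C1)O2 | intermediate (not isolated)
3 | (3S)-3-hydroxy-6-oxo-3-(propan-2-yl)heptanal | CC(C)[C@](CC=O)(O)CCC(C)=O | intermediate
4 | (5R,6Z)-5-(propan-2-yl)-5,7-bis[(triethylsilyl)oxy]hept-6-en-2-one (E isomer equally usable) | CC(C)[C@](/C=C\O[Si](CC)(CC)CC)(O[Si](CC)(CC)CC)CCC(C)=O | intermediate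
5 | 2-methylbut-1-en-3-yne | C=C(C)C#C | starting material
6 | lithium 3-methylbut-3-en-1-yn-1-ide | [Li]C#CC(C)=C | intermediate (not isolated)
7 | lithium (5RS,8R,9Z)-2,5-dimethyl-8-(propan-2-yl)-8,10-bis[(triethylsilyl)oxy]deca-1,9-dien-3-yn-5-olate | CC(C)[C@](/C=C\O[Si](CC)(CC)CC)(O[Si](CC)(CC)CC)CCC(C)(O[Li])C#CC(C)=C | intermediate (not isolated)
8 | (5RS,8R,9Z)-2,5-dimethyl-8-(propan-2-yl)-8,10-bis[(triethylsilyl)oxy]deca-1,9-dien-3-yn-5-yl acetate | CC(C)[C@](/C=C\O[Si](CC)(CC)CC)(O[Si](CC)(CC)CC)CCC(C)(OC(C)=O)C#CC(C)=C | intermediate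
9 | (3Z,5RS,8R,9Z)-2,5-dimethyl-8-(propan-2-yl)-8,10-bis[(triethylsilyl)oxy]deca-1,3,9-trien-5-yl acetate | CC(C)[C@](/C=C\O[Si](CC)(CC)CC)(O[Si](CC)(CC)CC)CCC(C)(OC(C)=O)/C=C\C(C)=C | intermediate
10 | (3R,3aS,4S,8R,8aS)-6,8a-dimethyl-3-(propan-2-yl)-3,4-bis[(triethylsilyl)oxy]-1,2,3,3a,4,5,8,8a-octahydroazulen-8-yl acetate (trans-fused; 1-methyl β, 4-O β, 5-H α, 6-O α, 10-OAc α) | CC[Si](CC)(CC)O[C@H]1CC(C)=C[C@@H](OC(C)=O)[C@@]2(C)CC[C@@](O[Si](CC)(CC)CC)(C(C)C)[C@H]12 | intermediate (not isolated)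
11 | (3R,3aS,4S,8R,8aS)-3,4-dihydroxy-6,8a-dimethyl-3-(propan-2-yl)-1,2,3,3a,4,5,8,8a-octahydroazulen-8-yl acetate (10α-acetoxydauc-8-ene-4β,6α-diol) | O[C@H]1CC(C)=C[C@@H](OC(C)=O)[C@@]2(C)CC[C@@](O)(C(C)C)[C@H]12 | intermediate
12 | (3R,3aS,4S,8R,8aS)-8-(acetyloxy)-3-hydroxy-6,8a-dimethyl-3-(propan-2-yl)-1,2,3,3a,4,5,8,8a-octahydroazulen-4-yl 4-methoxybenzoate (CNP0256979.2) | COc1ccc(C(=O)O[C@H]2CC(C)=C[C@@H](OC(C)=O)[C@@]3(C)CC[C@@](O)(C(C)C)[C@H]23)cc1 | target

**Totals and risks**

Total step count: 6. Longest linear sequence: 6 steps (from 1; 5 is bought).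

Step 5 is the most likely to fail. The (Z)-pentadienyl cation can electrocyclise or eliminate, the Z geometry can be lost, the cis-cyclopentane can divert to an oxa-bridged product, and acetate return can lose to elimination. The fallback separates the two ring closures and moves the first one to the alkyne stage, where the cation is linear and can do none of these things. It sets out from 8: BF3·OEt2 in CH2Cl2 at −78 °C ionises the tertiary propargylic acetate and the silyl enol ether closes the five-membered ring (intramolecular propargylic alkylation) to give (1R,2S,5R)-2-methyl-2-(3-methylbut-3-en-1-yn-1-yl)-5-(propan-2-yl)-5-[(triethylsilyl)oxy]cyclopentane-1-carbaldehyde F1, whose C2 configuration has to be confirmed at this stage because the slim alkynyl group biases the closure less than the dienyl group does. Semi-hydrogenation over Pd on CaCO3 poisoned with Pb(OAc)2 gives (1R,2R,5R)-2-methyl-2-[(1Z)-3-methylbuta-1,3-dien-1-yl]-5-(propan-2-yl)-5-[(triethylsilyl)oxy]cyclopentane-1-carbaldehyde F2. BF3·OEt2 with acetic acid in CH2Cl2 at −40 °C then closes the seven-membered ring by the diene–Prins reaction with acetate capture at C10, giving (3R,3aS,4S,8R,8aS)-4-hydroxy-6,8a-dimethyl-3-(propan-2-yl)-3-[(triethylsilyl)oxy]-1,2,3,3a,4,5,8,8a-octahydroazulen-8-yl acetate F3, and HF·pyridine brings the material back to the route at 11.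

Step 2 is the second risk. The aldehyde-over-ketone selectivity of the silylation is not secured, the β-hydroxy aldehyde 3 is fragile, and its hydroxy ketone end can close to a hemiketal. The fallback differentiates the two carbonyls with a protecting group and makes the enol ether only after the ketone has been consumed. It sets out from 3: chemoselective acetalisation of the aldehyde (HC(OMe)3, MeOH, pyridinium p-toluenesulfonate) gives (5S)-5-hydroxy-7,7-dimethoxy-5-(propan-2-yl)heptan-2-one F4, and silylation of the tertiary alcohol (Et3SiOTf, 2,6-lutidine, −78 °C) gives (5S)-7,7-dimethoxy-5-(propan-2-yl)-5-[(triethylsilyl)oxy]heptan-2-one F5. Addition of acetylide 6 and acetylation as in step 3 give (5RS,8S)-10,10-dimethoxy-2,5-dimethyl-8-(propan-2-yl)-8-[(triethylsilyl)oxy]dec-1-en-3-yn-5-yl acetate F6, and mild acetal hydrolysis (LiBF4, wet MeCN) gives (5RS,8S)-2,5-dimethyl-10-oxo-8-(propan-2-yl)-8-[(triethylsilyl)oxy]dec-1-en-3-yn-5-yl acetate F7. Et3SiOTf/Et3N then converts the aldehyde into the silyl enol ether, and the sequence comes back to the route at 8.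

Step 4 is the third risk, through over-reduction of the enyne and the lability of the (Z)-dienyl tertiary acetate. The fallback builds the Z alkene by cross-coupling instead of hydrogenation. It sets out from 4: HC≡CMgBr adds to the ketone to give (3RS,6R,7Z)-3-methyl-6-(propan-2-yl)-6,8-bis[(triethylsilyl)oxy]oct-7-en-1-yn-3-ol F8, and N-iodosuccinimide with AgNO3 (cat.) gives (3RS,6R,7Z)-1-iodo-3-methyl-6-(propan-2-yl)-6,8-bis[(triethylsilyl)oxy]oct-7-en-1-yn-3-ol F9. Diimide from 2-nitrobenzenesulfonylhydrazide and Et3N reduces it to (1Z,3RS,6R,7Z)-1-iodo-3-methyl-6-(propan-2-yl)-6,8-bis[(triethylsilyl)oxy]octa-1,7-dien-3-ol F10. Suzuki–Miyaura coupling with isopropenylboronic acid pinacol ester (Pd(PPh3)4, a zerovalent palladium complex; aqueous K3PO4) gives with retention (3Z,5RS,8R,9Z)-2,5-dimethyl-8-(propan-2-yl)-8,10-bis[(triethylsilyl)oxy]deca-1,3,9-trien-5-ol F11, and O-acetylation of the tertiary alcohol (LiN(SiMe3)2, then Ac2O) comes back to the route at 9.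

**Further compounds**

F1 | step 5 | (1R,2S,5R)-2-methyl-2-(3-methylbut-3-en-1-yn-1-yl)-5-(propan-2-yl)-5-[(triethylsilyl)oxy]cyclopentane-1-carbaldehyde | C=C(C)C#C[C@@]1(C)CC[C@@](O[Si](CC)(CC)CC)(C(C)C)[C@@H]1C=O
F2 | step 5 | (1R,2R,5R)-2-methyl-2-[(1Z)-3-methylbuta-1,3-dien-1-yl]-5-(propan-2-yl)-5-[(triethylsilyl)oxy]cyclopentane-1-carbaldehyde | C=C(C)\C=C/[C@@]1(C)CC[C@@](O[Si](CC)(CC)CC)(C(C)C)[C@@H]1C=O
F3 | step 5 | (3R,3aS,4S,8R,8aS)-4-hydroxy-6,8a-dimethyl-3-(propan-2-yl)-3-[(triethylsilyl)oxy]-1,2,3,3a,4,5,8,8a-octahydroazulen-8-yl acetate | O[C@H]1CC(C)=C[C@@H](OC(C)=O)[C@@]2(C)CC[C@@](O[Si](CC)(CC)CC)(C(C)C)[C@H]12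
F4 | step 2 | (5S)-5-hydroxy-7,7-dimethoxy-5-(propan-2-yl)heptan-2-one | CC(C)[C@](CC(OC)OC)(O)CCC(C)=O
F5 | step 2 | (5S)-7,7-dimethoxy-5-(propan-2-yl)-5-[(triethylsilyl)oxy]heptan-2-one | CC(C)[C@](CC(OC)OC)(O[Si](CC)(CC)CC)CCC(C)=O
F6 | step 2 | (5RS,8S)-10,10-dimethoxy-2,5-dimethyl-8-(propan-2-yl)-8-[(triethylsilyl)oxy]dec-1-en-3-yn-5-yl acetate | CC(C)[C@](CC(OC)OC)(O[Si](CC)(CC)CC)CCC(C)(OC(C)=O)C#CC(C)=C
F7 | step 2 | (5RS,8S)-2,5-dimethyl-10-oxo-8-(propan-2-yl)-8-[(triethylsilyl)oxy]dec-1-en-3-yn-5-yl acetate | CC(C)[C@](CC=O)(O[Si](CC)(CC)CC)CCC(C)(OC(C)=O)C#CC(C)=C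
F8 | step 4 | (3RS,6R,7Z)-3-methyl-6-(propan-2-yl)-6,8-bis[(triethylsilyl)oxy]oct-7-en-1-yn-3-ol | CC(C)[C@](/C=C\O[Si](CC)(CC)CC)(O[Si](CC)(CC)CC)CCC(C)(O)C#C
F9 | step 4 | (3RS,6R,7Z)-1-iodo-3-methyl-6-(propan-2-yl)-6,8-bis[(triethylsilyl)oxy]oct-7-en-1-yn-3-ol | CC(C)[C@](/C=C\O[Si](CC)(CC)CC)(O[Si](CC)(CC)CC)CCC(C)(O)C#CI
F10 | step 4 | (1Z,3RS,6R,7Z)-1-iodo-3-methyl-6-(propan-2-yl)-6,8-bis[(triethylsilyl)oxy]octa-1,7-dien-3-ol | CC(C)[C@](/C=C\O[Si](CC)(CC)CC)(O[Si](CC)(CC)CC)CCC(C)(O)/C=C\I
F11 | step 4 | (3Z,5RS,8R,9Z)-2,5-dimethyl-8-(propan-2-yl)-8,10-bis[(triethylsilyl)oxy]deca-1,3,9-trien-5-ol | CC(C)[C@](/C=C\O[Si](CC)(CC)CC)(O[Si](CC)(CC)CC)CCC(C)(O)/C=C\C(C)=C
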